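North-east, the one earlier run, was what I had for reading this flask, which held less starting material at the same added ligand.

the same everywhere: catalyst 0.44 mol%; added ligand 0.10 mM

| charge | starting material | other conformer | remark | time |
|---|---|---|---|---|
| north-east | 0.015 M | 0.10 equiv | run made earlier |  |
| flask | 0.010 M | 0.100 equiv |  | 10 h |

north-east run (percent of the starting material and other conformer together charged)

| time / h | target / % | isomer of the product / % |
|---|---|---|
| 0.667 | 9 | 3 |
| 1.33 | 14 | 10 |
| 2.00 | 15 | 13 |
| 2.50 | 18 | 15 |
| 3.00 | 21 | 17 |

(each reading ± 1.5 percentage points)

1. share of target in target plus isomer of the product at 5.0 min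
2. share of target in target plus isomer of the product at 50 min
3. share of target in target plus isomer of the product at 10 h

- the numbers in the tables scatter by 1.5 percentage points (one standard deviation)
- no earlier run changes the charge of catalyst; that part of a forecast is a guess

I drew the north-east curves first. Over the first reading, target rose at 0.135 h⁻¹ of the charge and the isomer of the product at 0.0450 h⁻¹. From 1.33 h to 3.00 h both rose at 0.0419 h⁻¹, so the target readings showed a slope falling before 1.33 h, a knee that rested on the first reading. The curves did not cross in the readings, and neither reached a level.

So I replaced the changing share by its mean, the pooled share: target summed over the north-east readings from 1.33 h on, divided by target plus isomer summed over the same readings, a selectivity read from those readings.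

target sum = 68.0%; isomer sum = 55.0%

pooled share = 55.3%, scatter 1.7 percentage points

The first north-east reading gave a share of 75.0%, which lay 20 points above that mean. That reading's own scatter was 9.9 points, so the gap was twice its scatter. I would not build on one such point, and my own reckoning, which was not the forecast's, put 55.3% at each asked time, guessing that the more dilute charge left it unmoved.

The forecast read “a fast, selective conversion of the other conformer to target” and gave 88% (68% to 99%), 70% (57% to 83%) and 51% (42% to 60%). It differed from my figure: its first two values stood higher and its last stood lower.

The flask gave 37.0%, 49.1% and 53.2%; its target and isomer stood level at 1.05 h, at 5.97% of the charge each.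

    catalyst + added ligand ⇌ idle complex, settled at all times (K = 29000 M⁻¹)
    catalyst ⇌ dormant form (K = 1.20, k = 0.0160 min⁻¹)
    starting material ⇌ other conformer (K = 0.0500, k = 0.00450 min⁻¹)
    starting material + catalyst → catalyst + target (k = 85.0 M⁻¹ min⁻¹)
    catalyst + other conformer → catalyst + isomer of the product (k = 1700 M⁻¹ min⁻¹)

Multiplied by the target plus isomer present in the flask at 10.0 h, the pooled share gives 33.6% of target, against 32.4% in the flask. In the neighbour flask charged with 4.0 × 10⁻⁵ M of added ligand, the same product gives 41.2%, against 40.9% at 10.0 h.

The readings are simulated with constants of no real substance; scatter was added.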